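**Plan**

- Numbering follows the 6-oxabicyclo[3.2.1]octane core: C1 prenyl bridgehead, C2 methylene, C3 prenyl methine, C4 CMe2, C5 isobutyryl bridgehead, O6, C7 lactone carbonyl, C8 ketone. C8 is bonded to both bridgeheads and C5 also carries the isobutyryl C=O, so C8–C5–acyl is an acylketene retron and C1–C7 an aldehyde enol ether.
- Retrosynthesis: the lactone comes from a lactol (C7 oxidation); O6–C5 and O6–C7 are cut to a formyl diketone enolate (enolate hydroxylation, lactol closure); this enolate is the fluoride-opened form of a bridged silyloxy dihydropyranone, which is cut at C8–C1 and O(acyl)–C7 (intramolecular acylketene hetero-Diels–Alder).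
- The open-chain tert-butyl β-keto ester is cut at C5–acyl (aldol, oxidation), C1–C2 (hydrazone alkylation) and C3–prenyl (auxiliary alkylation), back to 3,3-dimethylglutaric anhydride.
- Forward: the chain is assembled first; the cyclohexanone ring and a temporary oxygen bridge close together in the cycloaddition; fluoride opens the bridge and the five-membered lactone ring closes through the new C5 oxygen.
- Stereochemistry: C3 from the (S)-4-benzyloxazolidinone alkylation; C1 from the chair-like cycloaddition with the C3 prenyl group equatorial; C5 from hydroxylation syn to the axial formyl group, enforced by lactol closure (an oxygen put on C5 of the bridged adduct itself would be trans to C7 and could never close, hence the opening first).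

Key step: step 11

Assumption: compounds 1, 3, 5, 9 and 14 are purchasable; enol ether geometry, the keto ester epimer and the acetal and lactol epimers are carried on unseparated because these centres end up planar or oxidised.

**Step 1**
Reactants: 1 3,3-dimethylglutaric anhydride
Product: 2 5-tert-butoxy-3,3-dimethyl-5-oxopentanoic acid
Conditions: KOC(CH3)3, THF, 0 °C → rt; then 1 M HCl
Reagents that add atoms: potassium tert-butoxide, CC(C)(C)[O-].[K+]
Why: Alkoxide ring opening of a cyclic anhydride gives the half ester, and the symmetry of 1 allows only one product.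

**Step 2**
Reactants: 2 5-tert-butoxy-3,3-dimethyl-5-oxopentanoic acid; 3 (S)-4-benzyloxazolidin-2-one
Product: 4 tert-butyl 5-[(4S)-4-benzyl-2-oxooxazolidin-3-yl]-3,3-dimethyl-5-oxopentanoate
Conditions: t-BuCOCl, Et3N, THF, −20 °C; then 3, LiCl, −20 °C → rt
Reagents that add atoms: none
Why: N-Acylation of the oxazolidinone through the mixed pivalic anhydride is standard, and the nucleophile attacks the less hindered carbonyl of that anhydride.

**Step 3**
Reactants: 4 tert-butyl 5-[(4S)-4-benzyl-2-oxooxazolidin-3-yl]-3,3-dimethyl-5-oxopentanoate; 5 prenyl bromide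
Product: 6 tert-butyl (4S)-4-{[(4S)-4-benzyl-2-oxooxazolidin-3-yl]carbonyl}-3,3,7-trimethyloct-6-enoate
Conditions: NaN(SiMe3)2, THF, −78 °C; then 5, −78 → −40 °C
Reagents that add atoms: none
Why: Evans asymmetric alkylation: the imide is far more acidic than the tert-butyl ester, its chelated Z sodium enolate is shielded on one face by the benzyl group, and the allylic bromide enters from the open face to set C3 as (S) in 6, which is the (R) centre of the target (same geometry, changed priorities).

**Step 4**
Reactants: 6 tert-butyl (4S)-4-{[(4S)-4-benzyl-2-oxooxazolidin-3-yl]carbonyl}-3,3,7-trimethyloct-6-enoate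
Product: 7 tert-butyl (4S)-4-(hydroxymethyl)-3,3,7-trimethyloct-6-enoate
Conditions: LiBH4, H2O (1 equiv), Et2O, 0 °C; product used at once
Reagents that add atoms: none
Why: Reductive removal of the auxiliary with LiBH4 (hydride reduction of the exocyclic imide carbonyl) should spare the hindered tert-butyl ester and the alkene and does not touch C3.

**Step 5**
Reactants: 7 tert-butyl (4S)-4-(hydroxymethyl)-3,3,7-trimethyloct-6-enoate
Product: 8 tert-butyl (4S)-4-(iodomethyl)-3,3,7-trimethyloct-6-enoate
Conditions: I2, PPh3, imidazole, CH2Cl2, 0 °C → rt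
Reagents that add atoms: iodine, II
Why: Appel-type iodination converts the primary alcohol into the iodide under neutral conditions before the hydroxy ester can lactonise.

**Step 6**
Reactants: 9 5-methylhex-4-enal
Product: 10 (E)-1,1-dimethyl-2-(5-methylhex-4-en-1-ylidene)hydrazine
Conditions: Me2NNH2, MgSO4, CH2Cl2, rt
Reagents that add atoms: 1,1-dimethylhydrazine, CN(C)N
Why: Condensation of the aldehyde with 1,1-dimethylhydrazine gives the N,N-dimethylhydrazone, which serves as an aldehyde enolate equivalent.

**Step 7**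
Reactants: 8 tert-butyl (4S)-4-(iodomethyl)-3,3,7-trimethyloct-6-enoate; 10 (E)-1,1-dimethyl-2-(5-methylhex-4-en-1-ylidene)hydrazine
Product: 12 tert-butyl (4R)-4-(2-formyl-5-methylhex-4-en-1-yl)-3,3,7-trimethyloct-6-enoate (both C1 epimers), via alkylated hydrazone 11 (not isolated)
Conditions: 10, LiN(i-Pr)2, THF, 0 °C; then 8, DMPU, −78 °C → rt; then sat. aq. oxalic acid, Et2O, rt
Reagents that add atoms: water, O
Why: Corey–Enders alkylation of the lithiated hydrazone with the primary iodide forms the C1–C2 bond (DMPU offsets the β-branching), mild acid hydrolysis then releases the aldehyde without harming the tert-butyl ester, and the new centre C1 becomes planar in step 8.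

**Step 8**
Reactants: 12 tert-butyl (4R)-4-(2-formyl-5-methylhex-4-en-1-yl)-3,3,7-trimethyloct-6-enoate
Product: 13 tert-butyl (4R)-4-[2-({[tert-butyl(dimethyl)silyl]oxy}methylidene)-5-methylhex-4-en-1-yl]-3,3,7-trimethyloct-6-enoate (E/Z mixture)
Conditions: t-BuMe2SiOSO2CF3, Et3N, CH2Cl2, −78 → 0 °C
Reagents that add atoms: tert-butyldimethylsilyl trifluoromethanesulfonate, CC(C)(C)[Si](C)(C)OS(=O)(=O)C(F)(F)F
Why: Soft enolisation of the α-branched aldehyde with a silyl triflate and an amine gives the silyl enol ether, which also masks the aldehyde for the enolate chemistry that follows, and the short cold reaction should leave the tert-butyl ester intact.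

**Step 9**
Reactants: 13 tert-butyl (4R)-4-[2-({[tert-butyl(dimethyl)silyl]oxy}methylidene)-5-methylhex-4-en-1-yl]-3,3,7-trimethyloct-6-enoate; 14 isobutyraldehyde
Product: 15 tert-butyl (4R)-4-[2-({[tert-butyl(dimethyl)silyl]oxy}methylidene)-5-methylhex-4-en-1-yl]-2-(1-hydroxy-2-methylpropyl)-3,3,7-trimethyloct-6-enoate (diastereomer mixture)
Conditions: LiN(i-Pr)2, THF, −78 °C; then 14, −78 °C; aq. NH4Cl
Reagents that add atoms: none
Why: Aldol addition of the lithium ester enolate to isobutyraldehyde forms the bond from C5 to the acyl carbon, the silyl enol ether is inert to the amide base, and the two new centres need no control because one is oxidised next and the other is lost in the ketene.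

**Step 10**
Reactants: 15 tert-butyl (4R)-4-[2-({[tert-butyl(dimethyl)silyl]oxy}methylidene)-5-methylhex-4-en-1-yl]-2-(1-hydroxy-2-methylpropyl)-3,3,7-trimethyloct-6-enoate
Product: 16 tert-butyl (4R)-4-[2-({[tert-butyl(dimethyl)silyl]oxy}methylidene)-5-methylhex-4-en-1-yl]-3,3,7-trimethyl-2-(2-methylpropanoyl)oct-6-enoate (either C5 epimer)
Conditions: Dess–Martin periodinane, pyridine, CH2Cl2, 0 °C → rt
Reagents that add atoms: none
Why: Dess–Martin oxidation of a β-hydroxy ester to the β-keto ester runs under buffered non-acidic conditions that should leave the silyl enol ether and the alkenes alone.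

**Step 11**
Reactants: 16 tert-butyl (4R)-4-[2-({[tert-butyl(dimethyl)silyl]oxy}methylidene)-5-methylhex-4-en-1-yl]-3,3,7-trimethyl-2-(2-methylpropanoyl)oct-6-enoate
Product: 18 bridged silyloxy dihydropyranone (5S,7R)-4-{[tert-butyl(dimethyl)silyl]oxy}-8,8-dimethyl-5,7-bis(3-methylbut-2-en-1-yl)-2-(propan-2-yl)-3-oxabicyclo[3.3.1]non-1-en-9-one (either acetal epimer), via isobutyryl ketene 17 (not isolated)
Conditions: xylene (0.005 M), 4 Å molecular sieves, 140 °C, N2 stream; concentrate, use crude
Reagents that add atoms: none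
Why: Proposed new method: heating should expel tert-butanol from the enol form of 16 through a six-membered transition state to give the s-cis isobutyryl ketene 17, whose electrophilic ketene carbon C8 is attacked by the nucleophilic enol ether carbon C1 while the acyl oxygen closes on the silyloxy-bearing carbon C7 in an asynchronous hetero-Diels–Alder reaction. The closest known reactions are the intermolecular [4+2] additions of thermally generated acylketenes to enol ethers, which give 2-alkoxy-2,3-dihydropyran-4-ones, and type 2 intramolecular Diels–Alder reactions, which give bridgehead alkenes; the intramolecular type 2 variant with an acylketene is not known. The carbocycle closes by six-membered exo attack of C1 on the ketene carbon (the C4–C5 bond and the tether C4–C3–C2 are already in place), and the oxa ring closes by six-membered O–C7 bond formation spanning C1 and C5, which makes the bicycle bridged and puts the new enol ether double bond at bridgehead C5 of a bicyclo[3.3.1]nonene, a ring size that tolerates it. The quaternary centre C1 is set by a chair-like forming carbocycle in which the C3 prenyl group is equatorial and C7 is axial, as it must be to reach the acyl oxygen, so the two prenyl groups end up cis; the acetal centre C7 follows the enol ether geometry and is erased later. The step needs periselectivity for [4+2] over [2+2] closure or silyl transfer, secured by the electron-rich enol ether and the acyl oxygen held next to C7 (a silyl-transferred open isomer would in any case give the same enolate 19 in step 12), and it needs the facial selectivity at C1 described above.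

**Step 12**
Reactants: 18 bridged silyloxy dihydropyranone
Product: 20 lactol (1S,3R,5R)-7-hydroxy-4,4-dimethyl-1,3-bis(3-methylbut-2-en-1-yl)-5-(2-methylpropanoyl)-6-oxabicyclo[3.2.1]octan-8-one (both anomers), via formyl diketone enolate 19 (not isolated)
Conditions: Bu4NF (1.05 equiv), THF, −78 °C; then 2-(phenylsulfonyl)-3-phenyloxaziridine, −78 → 0 °C; aq. NH4Cl
Reagents that add atoms: 2-(phenylsulfonyl)-3-phenyloxaziridine, O=S(=O)(c1ccccc1)N1OC1c1ccccc1
Why: Fluoride cleaves the silyl acetal and the hemiacetal alkoxide opens, with relief of bridgehead alkene strain, to the C1 aldehyde and diketone enolate 19, which should undergo Davis enolate hydroxylation at C5 on the face of the axial formyl group (the other face is blocked by the pseudoaxial C4 methyl group), and only this cis alkoxide can add to the aldehyde, so closure of the five-membered lactol fixes C5 as in the target.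

**Step 13**
Reactants: 20 lactol
Product: 21 (1R,3R,5R)-4,4-dimethyl-1,3-bis(3-methylbut-2-en-1-yl)-5-(2-methylpropanoyl)-6-oxabicyclo[3.2.1]octane-7,8-dione
Conditions: Dess–Martin periodinane, CH2Cl2, rt
Reagents that add atoms: none
Why: Dess–Martin oxidation of a lactol to the lactone is routine, and the quaternary, non-enolisable centres C1 and C5 exclude epimerisation.

**Compound list**

1 | 3,3-dimethylglutaric anhydride | CC1(C)CC(=O)OC(=O)C1 | starting material
2 | 5-tert-butoxy-3,3-dimethyl-5-oxopentanoic acid | CC(C)(C)OC(=O)CC(C)(C)CC(=O)O | intermediate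
3 | (S)-4-benzyloxazolidin-2-one | O=C1N[C@@H](Cc2ccccc2)CO1 | starting material
4 | tert-butyl 5-[(4S)-4-benzyl-2-oxooxazolidin-3-yl]-3,3-dimethyl-5-oxopentanoate | CC(C)(C)OC(=O)CC(C)(C)CC(=O)N1[C@@H](Cc2ccccc2)COC1=O | intermediate
5 | prenyl bromide (1-bromo-3-methylbut-2-ene) | CC(C)=CCBr | starting material
6 | tert-butyl (4S)-4-{[(4S)-4-benzyl-2-oxooxazolidin-3-yl]carbonyl}-3,3,7-trimethyloct-6-enoate | CC(C)=CC[C@@H](C(C)(C)CC(=O)OC(C)(C)C)C(=O)N1[C@@H](Cc2ccccc2)COC1=O | intermediate
7 | tert-butyl (4S)-4-(hydroxymethyl)-3,3,7-trimethyloct-6-enoate | CC(C)=CC[C@@H](C(C)(C)CC(=O)OC(C)(C)C)CO | intermediate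
8 | tert-butyl (4S)-4-(iodomethyl)-3,3,7-trimethyloct-6-enoate | CC(C)=CC[C@@H](C(C)(C)CC(=O)OC(C)(C)C)CI | intermediate
9 | 5-methylhex-4-enal | CC(C)=CCCC=O | starting material
10 | (E)-1,1-dimethyl-2-(5-methylhex-4-en-1-ylidene)hydrazine | CC(C)=CCC/C=N/N(C)C | intermediate
11 | tert-butyl (4R)-4-{2-[(E)-(dimethylhydrazinylidene)methyl]-5-methylhex-4-en-1-yl}-3,3,7-trimethyloct-6-enoate (both epimers at the hydrazone-bearing carbon) | CC(C)=CC[C@@H](C(C)(C)CC(=O)OC(C)(C)C)CC(CC=C(C)C)/C=N/N(C)C | intermediate
12 | tert-butyl (4R)-4-(2-formyl-5-methylhex-4-en-1-yl)-3,3,7-trimethyloct-6-enoate (both epimers at the formyl-bearing carbon) | CC(C)=CC[C@@H](C(C)(C)CC(=O)OC(C)(C)C)CC(CC=C(C)C)C=O | intermediate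
13 | tert-butyl (4R)-4-[2-({[tert-butyl(dimethyl)silyl]oxy}methylidene)-5-methylhex-4-en-1-yl]-3,3,7-trimethyloct-6-enoate (E drawn, E/Z mixture) | CC(C)=CC[C@@H](C(C)(C)CC(=O)OC(C)(C)C)C/C(CC=C(C)C)=C/O[Si](C)(C)C(C)(C)C | intermediate
14 | isobutyraldehyde (2-methylpropanal) | CC(C)C=O | starting material
15 | tert-butyl (4R)-4-[2-({[tert-butyl(dimethyl)silyl]oxy}methylidene)-5-methylhex-4-en-1-yl]-2-(1-hydroxy-2-methylpropyl)-3,3,7-trimethyloct-6-enoate (mixture at the two new carbons, left undefined; E enol ether drawn) | CC(C)=CC[C@@H](C(C)(C)C(C(O)C(C)C)C(=O)OC(C)(C)C)C/C(CC=C(C)C)=C/O[Si](C)(C)C(C)(C)C | intermediate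
16 | tert-butyl (4R)-4-[2-({[tert-butyl(dimethyl)silyl]oxy}methylidene)-5-methylhex-4-en-1-yl]-3,3,7-trimethyl-2-(2-methylpropanoyl)oct-6-enoate (one C5 epimer and the E enol ether drawn) | CC(C)=CC[C@@H](C(C)(C)[C@H](C(=O)C(C)C)C(=O)OC(C)(C)C)C/C(CC=C(C)C)=C/O[Si](C)(C)C(C)(C)C | intermediate
17 | isobutyryl ketene, (6R)-6-[2-({[tert-butyl(dimethyl)silyl]oxy}methylidene)-5-methylhex-4-en-1-yl]-2,5,5,9-tetramethyl-4-(oxomethylidene)dec-8-en-3-one | CC(C)=CC[C@@H](C(C)(C)C(=C=O)C(=O)C(C)C)C/C(CC=C(C)C)=C/O[Si](C)(C)C(C)(C)C | intermediate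
18 | (5S,7R)-4-{[tert-butyl(dimethyl)silyl]oxy}-8,8-dimethyl-5,7-bis(3-methylbut-2-en-1-yl)-2-(propan-2-yl)-3-oxabicyclo[3.3.1]non-1-en-9-one (one acetal epimer drawn) | CC(C)=CC[C@@H]1C[C@@]2(CC=C(C)C)[C@@H](O[Si](C)(C)C(C)(C)C)OC(C(C)C)=C(C2=O)C1(C)C | intermediate
19 | tetrabutylammonium enolate of 4,4-dimethyl-1,5-bis(3-methylbut-2-enyl)-3-(2-methylpropanoyl)-2-oxocyclohexane-1-carbaldehyde (formyl carbon and ring prenyl configured as C1 and C3 of the target) | CC(C)=CC[C@@H]1C[C@@](CC=C(C)C)(C=O)C([O-])=C(C(=O)C(C)C)C1(C)C.CCCC[N+](CCCC)(CCCC)CCCC | intermediate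
20 | (1S,3R,5R)-7-hydroxy-4,4-dimethyl-1,3-bis(3-methylbut-2-en-1-yl)-5-(2-methylpropanoyl)-6-oxabicyclo[3.2.1]octan-8-one (one anomer drawn) | CC(C)=CC[C@@H]1C[C@@]2(CC=C(C)C)[C@H](O)O[C@](C(=O)C(C)C)(C2=O)C1(C)C | intermediate
21 | (1R,3R,5R)-4,4-dimethyl-1,3-bis(3-methylbut-2-en-1-yl)-5-(2-methylpropanoyl)-6-oxabicyclo[3.2.1]octane-7,8-dione | CC(C)=CC[C@@H]1C[C@@]2(CC=C(C)C)C(=O)O[C@](C(=O)C(C)C)(C2=O)C1(C)C | target

**Step count**

Total: 13 steps. Longest linear sequence: 12 steps (steps 1–5 and 7–13; step 6 is a one-step side branch).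

**Steps most likely to fail**

1. Step 11. The enol form needed for loss of tert-butanol is disfavoured at the congested C5, so ketene formation may be slower than pyrolysis of the tert-butyl ester, and the two-bond closure may divert to a cyclobutanone or proceed with low facial selectivity at C1. Fallback with known chemistry, from 11 to 20: hydrazone 11 is isolated by a neutral work-up in step 7 and treated with LiN(i-Pr)2 (THF, 0 °C → rt), so that the lithiated hydrazone acylates itself with the tert-butyl ester in a Dieckmann-type closure of the cyclohexanone to give keto hydrazone F1 (the small sp2 aldimine carbon is expected axial, prenyl groups cis). Soft-enolisation C-acylation at C5 (MgBr2·OEt2, i-Pr2NEt, isobutyryl chloride) gives diketone hydrazone F2. Davis hydroxylation of its potassium enolate (KN(SiMe3)2, then the oxaziridine) gives hydroxy diketone hydrazone F3, and hydrolysis of the hydrazone (CuCl2, aqueous THF) lets the aldehyde close to lactol 20.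

2. Step 12. Poor facial selectivity in the hydroxylation would leave a trans hydroxy aldehyde that cannot close, and fluoride or hydroxide may cleave the formyl group from the β-keto aldehyde by a retro-Claisen reaction. Fallback, from 18 to 21: the oxygen is delivered from C7 instead. Buffered desilylation (Bu4NF, AcOH, THF, 0 °C) gives formyl diketone F4. Pinnick oxidation (NaClO2, NaH2PO4, excess 2-methylbut-2-ene, t-BuOH/H2O, 0 °C) gives keto acid F5, which is kept cold. Oxidative lactonisation with a trivalent iodine reagent (PhI(OH)OTs, CH2Cl2) then lets the carboxylate attack the activated C5 enol from the only face it can reach, giving 21 directly.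

3. Step 7. Displacement at the β-branched iodide next to a quaternary carbon may be slow, so that elimination or proton transfer to the ester (followed by cyclobutane closure) competes. Fallback, from 7 to 12: the C1–C2 bond is made by olefination. Dess–Martin oxidation of 7 gives aldehyde F6. Horner–Wadsworth–Emmons reaction with diethyl (1-cyano-4-methylpent-3-en-1-yl)phosphonate (made from diethyl cyanomethylphosphonate, NaH and 5; NaH, THF) gives unsaturated nitrile F7. Conjugate reduction (Mg, MeOH) gives nitrile F8, and i-Bu2AlH (toluene, −78 °C) followed by aqueous acid gives aldehyde 12.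

**Further compounds**

F1 | step 11 | 2-[(E)-(dimethylhydrazinylidene)methyl]-5,5-dimethyl-2,4-bis(3-methylbut-2-en-1-yl)cyclohexan-1-one (C2 and C4 configured as C1 and C3 of the target) | CC(C)=CC[C@@H]1C[C@@](CC=C(C)C)(/C=N/N(C)C)C(=O)CC1(C)C
F2 | step 11 | 2-[(E)-(dimethylhydrazinylidene)methyl]-5,5-dimethyl-2,4-bis(3-methylbut-2-en-1-yl)-6-(2-methylpropanoyl)cyclohexan-1-one (C6 epimers and enol) | CC(C)=CC[C@@H]1C[C@@](CC=C(C)C)(/C=N/N(C)C)C(=O)C(C(=O)C(C)C)C1(C)C
F3 | step 11 | 6-hydroxy derivative of F2 with the hydroxyl cis to the hydrazone-bearing carbon | CC(C)=CC[C@@H]1C[C@@](CC=C(C)C)(/C=N/N(C)C)C(=O)[C@](O)(C(=O)C(C)C)C1(C)C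
F4 | step 12 | 4,4-dimethyl-1,5-bis(3-methylbut-2-enyl)-3-(2-methylpropanoyl)-2-oxocyclohexane-1-carbaldehyde (C3 epimers and enol) | CC(C)=CC[C@@H]1C[C@@](CC=C(C)C)(C=O)C(=O)C(C(=O)C(C)C)C1(C)C
F5 | step 12 | 4,4-dimethyl-1,5-bis(3-methylbut-2-enyl)-3-(2-methylpropanoyl)-2-oxocyclohexane-1-carboxylic acid | CC(C)=CC[C@@H]1C[C@@](CC=C(C)C)(C(=O)O)C(=O)C(C(=O)C(C)C)C1(C)C
F6 | step 7 | tert-butyl (4S)-4-formyl-3,3,7-trimethyloct-6-enoate | CC(C)=CC[C@@H](C(C)(C)CC(=O)OC(C)(C)C)C=O
F7 | step 7 | tert-butyl (4R)-4-[(Z)-2-cyano-5-methylhexa-1,4-dien-1-yl]-3,3,7-trimethyloct-6-enoate (Z drawn, E/Z mixture) | CC(C)=CC[C@@H](C(C)(C)CC(=O)OC(C)(C)C)/C=C(/CC=C(C)C)C#N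
F8 | step 7 | tert-butyl (4R)-4-(2-cyano-5-methylhex-4-en-1-yl)-3,3,7-trimethyloct-6-enoate (both epimers at the nitrile-bearing carbon) | CC(C)=CC[C@@H](C(C)(C)CC(=O)OC(C)(C)C)CC(C#N)CC=C(C)C
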